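**Plan**

- Retrosynthesis: the N-oxide oxygen is removed first. The side chain is then cut at C2'=C3' (Wittig) to a C5 acetaldehyde and traced to an exocyclic C5 alkylidene acetate. Ring B is finally cut at both C4a–C5 and C8–C8a.
- Enabling feature: in ring A the fusion carbons C4a and C8a are neighbours. C4a can carry iodine beside the C4 methoxyl, and C8a holds the only ring C–H, so palladium placed at C4a can be relayed by norbornene to C8a and return to C4a.
- Forward: ring A is taken fully substituted from a 4-pyridone (iodination, chlorination, methoxide exchange). Ring B is then annulated in one operation with a bromoenoate made by cross-metathesis.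
- The chain is completed by conjugate reduction, ester-to-aldehyde reduction, Wittig olefination and hydrogenation; N-oxidation comes last.
- Stereochemistry: C5, the only stereocentre, is set by catalyst-controlled copper hydride conjugate reduction of the E-enoate. The centre is (5S) up to the alkene and becomes (5R) on saturation only because the side chain then ranks below C6.

Key step: step 5

Assumption: the sense of induction in step 6 is assigned by analogy with (E)-β-aryl-β-alkyl enoates, the (S)-bisphosphine being expected to deliver hydride to the Re face of C5; if the correlation is inverted for this peri-methoxylated exocyclic enoate, the (R)-ligand is used in the same step with no other change.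

**Step 1**
Reactants: 1 3-methoxy-2-methylpyridin-4(1H)-one
Product: 2 5-iodo-3-methoxy-2-methylpyridin-4(1H)-one
Conditions: N-iodosuccinimide (1.05 equiv), DMF, rt to 50 °C
Reagents that add atoms: N-iodosuccinimide, O=C1CCC(=O)N1I
Why: Electrophilic iodination of the vinylogous amide should occur at C5, the only free carbon α to the carbonyl, since C3 is blocked by the methoxyl and C6 is the electrophilic terminus.

**Step 2**
Reactants: 2 5-iodo-3-methoxy-2-methylpyridin-4(1H)-one
Product: 3 4-chloro-5-iodo-3-methoxy-2-methylpyridine
Conditions: POCl3 (neat), 100 °C; ice/aq. NaHCO3 work-up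
Reagents that add atoms: phosphoryl chloride, O=P(Cl)(Cl)Cl
Why: Deoxychlorination of a 4-pyridone via O-phosphorylation and chloride addition–elimination at C4 is standard and leaves the aryl iodide and methyl ether untouched.

**Step 3**
Reactants: 3 4-chloro-5-iodo-3-methoxy-2-methylpyridine
Product: 4 5-iodo-3,4-dimethoxy-2-methylpyridine
Conditions: NaOMe (3 equiv), DMSO, 90 °C
Reagents that add atoms: sodium methoxide, [Na+].[O-]C
Why: Nucleophilic aromatic substitution should take place only at C4, where the Meisenheimer adduct places its charge on nitrogen, while the iodide at the unactivated β-position is retained.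

**Step 4**
Reactants: 5 5-bromopent-1-ene; 6 ethyl acrylate (3 equiv)
Product: 7 ethyl (2E)-6-bromohex-2-enoate
Conditions: second-generation Grubbs catalyst (3 mol%), CH2Cl2, 40 °C
Reagents that add atoms: none
Why: Cross-metathesis of a terminal alkene with an excess of an acrylate is a reliable E-selective pairing of an electron-rich and an electron-poor olefin, driven by loss of ethylene.

**Step 5**
Reactants: 4 5-iodo-3,4-dimethoxy-2-methylpyridine; 7 ethyl (2E)-6-bromohex-2-enoate (1.5 equiv)
Product: 8 ethyl (2E)-2-(3,4-dimethoxy-2-methyl-7,8-dihydroquinolin-5(6H)-ylidene)acetate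
Conditions: Pd(OAc)2 (10 mol%), tri(2-furyl)phosphine (20 mol%), norbornene (2 equiv), Cs2CO3 (3 equiv), MeCN, 85 °C
Reagents that add atoms: none
Why: Zerovalent palladium inserts into the C4a–I bond, norbornene inserts, and the resulting alkylpalladium palladates the C8a–H bond to a five-membered divalent palladacycle; the primary bromide of 7 then adds oxidatively to give tetravalent palladium, and reductive elimination forms C8–C8a. With C4 (methoxyl) and C8a (new alkyl) both substituted, β-carbon elimination expels norbornene and returns palladium to C4a, which adds across the tethered enoate and undergoes β-hydride elimination to the conjugated exocyclic alkene, forming C4a–C5. The closest known reaction is the Catellani ortho-alkylation with ipso-Heck termination of ortho-substituted aryl iodides with ω-bromoalkyl enoates, which gives benzo-fused six-membered rings bearing an alkylidene acetate; here it is applied to an iodopyridine. Ring B closes by 6-exo-trig syn carbopalladation. No stereocentre is formed, and the E geometry follows from syn insertion and syn β-hydride elimination, which place the ester anti to the pyridine. The step needs a single alkylation at C8a before any Heck event; this is secured by the C4 methoxyl blocking the second ortho site, by C8a carrying the only ring hydrogen, and by the excess norbornene, which intercepts the arylpalladium faster than the enoate does.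

**Step 6**
Reactants: 8 ethyl (2E)-2-(3,4-dimethoxy-2-methyl-7,8-dihydroquinolin-5(6H)-ylidene)acetate
Product: 9 ethyl 2-[(5S)-3,4-dimethoxy-2-methyl-5,6,7,8-tetrahydroquinolin-5-yl]acetate
Conditions: Cu(OAc)2·H2O (5 mol%), (S)-DTBM-SEGPHOS (5.5 mol%), (EtO)2MeSiH (3 equiv), t-BuOH (2 equiv), toluene, 0 °C to rt
Reagents that add atoms: none
Why: Ligated copper hydride adds 1,4 to the geometrically pure β,β-disubstituted E-enoate (asymmetric conjugate reduction), the chiral bisphosphine pocket being expected to direct hydride to the Re face of C5 and so set (5S), while t-BuOH protonates the copper enolate and turns the catalyst over.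

**Step 7**
Reactants: 9 ethyl 2-[(5S)-3,4-dimethoxy-2-methyl-5,6,7,8-tetrahydroquinolin-5-yl]acetate
Product: 10 2-[(5S)-3,4-dimethoxy-2-methyl-5,6,7,8-tetrahydroquinolin-5-yl]acetaldehyde
Conditions: i-Bu2AlH (1.1 equiv), CH2Cl2, −78 °C; MeOH then aq. potassium sodium tartrate
Reagents that add atoms: none
Why: Partial reduction of an ester with i-Bu2AlH at low temperature stops at the aluminium hemiacetal, which releases the aldehyde only on work-up; C5 is not α to the carbonyl and cannot epimerise.

**Step 8**
Reactants: 10 2-[(5S)-3,4-dimethoxy-2-methyl-5,6,7,8-tetrahydroquinolin-5-yl]acetaldehyde; 11 (3-phenylpropyl)triphenylphosphonium bromide (1.3 equiv)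
Product: 13 (5S)-3,4-dimethoxy-2-methyl-5-[(2Z)-5-phenylpent-2-en-1-yl]-5,6,7,8-tetrahydroquinoline, via triphenyl(3-phenylpropylidene)phosphorane 12 (not isolated)
Conditions: 11, NaN(SiMe3)2 (1.25 equiv), THF, 0 °C; then 10, −78 °C to rt
Reagents that add atoms: none
Why: Wittig olefination with a non-stabilised ylide joins the three-carbon phenylpropyl unit to the aldehyde carbon, mainly as the Z-alkene, whose geometry is irrelevant because it is erased in the next step.

**Step 9**
Reactants: 13 (5S)-3,4-dimethoxy-2-methyl-5-[(2Z)-5-phenylpent-2-en-1-yl]-5,6,7,8-tetrahydroquinoline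
Product: 14 (5R)-3,4-dimethoxy-2-methyl-5-(5-phenylpentyl)-5,6,7,8-tetrahydroquinoline
Conditions: H2 (1 atm), 10% Pd/C, EtOAc, rt
Reagents that add atoms: none
Why: Heterogeneous hydrogenation saturates the isolated disubstituted alkene under conditions that leave the pyridine and benzene rings intact; C5 is untouched and its descriptor changes only through the CIP ranking.

**Step 10**
Reactants: 14 (5R)-3,4-dimethoxy-2-methyl-5-(5-phenylpentyl)-5,6,7,8-tetrahydroquinoline
Product: 15 (5R)-3,4-dimethoxy-2-methyl-5-(5-phenylpentyl)-5,6,7,8-tetrahydroquinoline 1-oxide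
Conditions: mCPBA (1.2 equiv), CH2Cl2, 0 °C to rt
Reagents that add atoms: 3-chloroperoxybenzoic acid, OOC(=O)c1cccc(Cl)c1
Why: Peracid N-oxidation of an electron-rich trialkyl dialkoxy pyridine is routine, and no other oxidisable group remains once the alkene has been hydrogenated.

**Compound list**

1 | 3-methoxy-2-methylpyridin-4(1H)-one | COc1c(C)[nH]ccc1=O | starting material
2 | 5-iodo-3-methoxy-2-methylpyridin-4(1H)-one | COc1c(C)[nH]cc(I)c1=O | intermediate
3 | 4-chloro-5-iodo-3-methoxy-2-methylpyridine | COc1c(C)ncc(I)c1Cl | intermediate
4 | 5-iodo-3,4-dimethoxy-2-methylpyridine | COc1c(OC)c(C)ncc1I | intermediate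
5 | 5-bromopent-1-ene | C=CCCCBr | starting material
6 | ethyl acrylate | C=CC(=O)OCC | starting material
7 | ethyl (2E)-6-bromohex-2-enoate | CCOC(=O)/C=C/CCCBr | intermediate
8 | ethyl (2E)-2-(3,4-dimethoxy-2-methyl-7,8-dihydroquinolin-5(6H)-ylidene)acetate | CCOC(=O)/C=C1\CCCc2nc(C)c(OC)c(OC)c12 | intermediate
9 | ethyl 2-[(5S)-3,4-dimethoxy-2-methyl-5,6,7,8-tetrahydroquinolin-5-yl]acetate | COc1c(OC)c(C)nc2c1[C@H](CC(=O)OCC)CCC2 | intermediate
10 | 2-[(5S)-3,4-dimethoxy-2-methyl-5,6,7,8-tetrahydroquinolin-5-yl]acetaldehyde | COc1c(OC)c(C)nc2c1[C@H](CC=O)CCC2 | intermediate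
11 | (3-phenylpropyl)triphenylphosphonium bromide | [Br-].c1ccc(cc1)CCC[P+](c1ccccc1)(c1ccccc1)c1ccccc1 | starting material
12 | triphenyl(3-phenylpropylidene)phosphorane | c1ccc(cc1)CCC=P(c1ccccc1)(c1ccccc1)c1ccccc1 | intermediate
13 | (5S)-3,4-dimethoxy-2-methyl-5-[(2Z)-5-phenylpent-2-en-1-yl]-5,6,7,8-tetrahydroquinoline | COc1c(OC)c(C)nc2c1[C@H](C/C=C\CCc1ccccc1)CCC2 | intermediate
14 | (5R)-3,4-dimethoxy-2-methyl-5-(5-phenylpentyl)-5,6,7,8-tetrahydroquinoline | COc1c(OC)c(C)nc2c1[C@H](CCCCCc1ccccc1)CCC2 | intermediate
15 | (5R)-3,4-dimethoxy-2-methyl-5-(5-phenylpentyl)-5,6,7,8-tetrahydroquinoline 1-oxide | COc1c(OC)c(C)[n+]([O-])c2c1[C@H](CCCCCc1ccccc1)CCC2 | target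

**Step count**

Total: 10 steps. Longest linear sequence: 9 steps (steps 1–3 and 5–10, from 1 to 15); step 4 is a one-step side branch.

**Steps most likely to fail**

Step 5. The palladium/norbornene relay may stall on this heteroaryl iodide. Possible causes are binding of the pyridine nitrogen to palladium, slow palladation of the C–H next to nitrogen, quaternisation of the nitrogen by the primary bromide, or direct Heck coupling at C4a before the relay has run. The fallback forms the same two bonds in separate operations and sets out from 4. A decarboxylative Minisci alkylation with hex-5-enoic acid (AgNO3 cat., (NH4)2S2O8, CF3CO2H, CH2Cl2/H2O, 40 °C) should attack the protonated pyridine at its only free position and give 5-iodo-3,4-dimethoxy-2-methyl-6-(pent-4-en-1-yl)pyridine F1. Cross-metathesis of F1 with ethyl acrylate 6 (second-generation Grubbs catalyst, CH2Cl2, 40 °C) should give ethyl (2E)-6-(3-iodo-4,5-dimethoxy-6-methylpyridin-2-yl)hex-2-enoate F2. An intramolecular 6-exo-trig Heck reaction of F2 (Pd(OAc)2, PPh3, Et3N, MeCN, 80 °C) then returns to the route at 8.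

Step 6. Turnover may be slow and facial discrimination poor at the hindered exocyclic β-carbon beside the peri methoxyl. Enantiopurity may also be eroded if the double bond isomerises (E to Z, or into the ring) before hydride transfer. The fallback sets out from 8 and moves the asymmetric step to a hydroxyl-directed hydrogenation. 1,2-Reduction with i-Bu2AlH (2.2 equiv, CH2Cl2, −78 °C) should give (2E)-2-(3,4-dimethoxy-2-methyl-7,8-dihydroquinolin-5(6H)-ylidene)ethan-1-ol F3. Hydrogenation of F3 with Ru(OAc)2[(S)-BINAP] under H2 in MeOH, the ligand antipode being chosen for the (5S) sense, should give 2-[(5S)-3,4-dimethoxy-2-methyl-5,6,7,8-tetrahydroquinolin-5-yl]ethan-1-ol F4. Oxidation of F4 with Dess–Martin periodinane (CH2Cl2, rt) returns to the route at 10, bypassing 9.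

Step 7. The aluminium hemiacetal may collapse before the quench, so that a second hydride is delivered and the reaction runs on past the aldehyde oxidation level. The fallback sets out from 9 and uses an acyl derivative that cannot over-reduce. Treatment with MeNH(OMe)·HCl and i-PrMgCl (THF, −20 °C) should give N-methoxy-N-methyl-2-[(5S)-3,4-dimethoxy-2-methyl-5,6,7,8-tetrahydroquinolin-5-yl]acetamide F5. Reduction of F5 with LiAlH4 (THF, −40 °C) forms a stable chelate that releases the aldehyde only on hydrolysis, returning to the route at 10.

**Further compounds**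

F1 | step 5 | 5-iodo-3,4-dimethoxy-2-methyl-6-(pent-4-en-1-yl)pyridine | COc1c(OC)c(C)nc(CCCC=C)c1I
F2 | step 5 | ethyl (2E)-6-(3-iodo-4,5-dimethoxy-6-methylpyridin-2-yl)hex-2-enoate | CCOC(=O)/C=C/CCCc1nc(C)c(OC)c(OC)c1I
F3 | step 6 | (2E)-2-(3,4-dimethoxy-2-methyl-7,8-dihydroquinolin-5(6H)-ylidene)ethan-1-ol | OC/C=C1\CCCc2nc(C)c(OC)c(OC)c12
F4 | step 6 | 2-[(5S)-3,4-dimethoxy-2-methyl-5,6,7,8-tetrahydroquinolin-5-yl]ethan-1-ol | COc1c(OC)c(C)nc2c1[C@H](CCO)CCC2
F5 | step 7 | N-methoxy-N-methyl-2-[(5S)-3,4-dimethoxy-2-methyl-5,6,7,8-tetrahydroquinolin-5-yl]acetamide | COc1c(OC)c(C)nc2c1[C@H](CC(=O)N(C)OC)CCC2
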